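**Strategy.** The chromone is cut back to its benzene ring, which is built, not bought. Ring A carries three contiguous substituents (O1 on C8a, C4 on C4a, OH on C5), the signature of a vinylketene/alkoxyalkyne benzannulation. Heating cyclobutenone with a silyl-protected 1-ethoxy-1,4-diyn-3-ol should forge C4a–C8a, C5–C6 and C8–C8a in one operation. The expected product is a 2-substituted 3-ethoxyphenol whose ortho side chain brings in the remaining pyranone carbons (C2–C4) and the C15 tail. The precursor is a racemic bis-propargylic TBS ether with an ethoxyalkyne on one side and the heptadecyne-derived alkyne on the other. Desilylation, oxidation, amine-relayed O1–C2 closure and de-ethylation finish the pyranone ring.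

Key step: step 6

Remark on the chemistry: the target is achiral; the carbinol stereocenter carried between the acetylide addition and the oxidation step is racemic throughout and is removed by that oxidation, so no stereocontrol is planned.

Step 1
Reactants: 1 heptadec-1-yne
Product: 3 octadec-2-ynal, via lithium heptadec-1-yn-1-ide 2 (not isolated)
Conditions: n-BuLi, THF, −40 °C; DMF, −40 °C to rt; reverse quench into 10% aq. KH2PO4/MTBE, 5 °C
Reagents that add atoms: N,N-dimethylformamide (DMF), CN(C)C=O
Why: Formylation of a lithium acetylide with DMF is a standard acetylide acylation, and the buffered reverse quench should release the ynal from the hemiaminal salt before the liberated dimethylamine can add to the triple bond; no stereocenter is formed.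

Step 2
Reactants: 3 octadec-2-ynal; 4 ethoxyacetylene
Product: 6 racemic 1-ethoxyicosa-1,4-diyn-3-ol, via lithium ethoxyacetylide 5 (not isolated)
Conditions: 4, n-BuLi, THF, −78 °C; then 3, −78 °C; H2O quench; crude product or Et3N-deactivated silica
Reagents that add atoms: none
Why: 1,2-Addition of a lithium alkynide to an aldehyde should give the bis-propargylic carbinol, whose one new stereocenter forms without facial bias and is carried as the racemate, while the acid-free quench guards the ethoxyalkynyl carbinol against Meyer–Schuster rearrangement.

Step 3
Reactants: 6 racemic 1-ethoxyicosa-1,4-diyn-3-ol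
Product: 7 racemic tert-butyl[(1-ethoxyicosa-1,4-diyn-3-yl)oxy]dimethylsilane
Conditions: TBSCl, imidazole, DMF, 0 °C to rt
Reagents that add atoms: tert-butyldimethylsilyl chloride (TBSCl), CC(C)(C)[Si](C)(C)Cl
Why: Imidazole-promoted O-silylation of a secondary alcohol is routine, keeps the medium basic for the acid-labile ynol ether, and masks a hydroxyl that would otherwise be open to Meyer–Schuster rearrangement and to acylation by ketenes in the key step.

Step 4
Reactants: 8 3-oxocyclobutane-1-carboxylic acid
Product: 9 3-bromocyclobutan-1-one
Conditions: HgO (red), Br2, MgSO4, CH2Cl2, reflux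
Reagents that add atoms: bromine, BrBr
Why: Bromodecarboxylation through the acyl hypobromite (Cristol–Firth variant of the Hunsdiecker reaction) is established for this acid and should leave the ketone untouched, with MgSO4 taking up the water formed.

Step 5
Reactants: 9 3-bromocyclobutan-1-one
Product: 10 cyclobut-2-en-1-one
Conditions: n-Bu3N, neat, rt, reduced pressure, product collected at −78 °C and used at once as a cold toluene solution
Reagents that add atoms: none
Why: The β-bromo ketone should lose HBr by an E1cB-type β-elimination with the hindered, non-nucleophilic amine, and distilling the volatile enone out as it forms keeps it away from base and from itself.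

Step 6
Reactants: 10 cyclobut-2-en-1-one; 7 racemic tert-butyl[(1-ethoxyicosa-1,4-diyn-3-yl)oxy]dimethylsilane
Product: 15 racemic 2-[1-(tert-butyldimethylsilyloxy)octadec-2-yn-1-yl]-3-ethoxyphenol, via vinylketene 11 (not isolated), via 4-vinylcyclobutenone adduct 12 (not isolated), via dienylketene 13 (not isolated), via cyclohexa-2,4-dienone tautomer 14 (not isolated)
Conditions: 7 (1 equiv), 10 (2 equiv, in two portions), degassed toluene, base-washed sealed tube, 80 °C; 100 °C only after 7 is consumed; K2CO3, MeOH, rt work-up
Reagents that add atoms: none
Why: At 80 °C compound 10 opens reversibly (conrotatory four-electron electrocyclic cleavage of the C(=O)–CH2 bond) to vinylketene 11, whose ketene C=C is trapped by the ynol ether of 7 in a regioselective [2+2] cycloaddition, the nucleophilic alkyne carbon that carries the silyloxy side chain bonding to the ketene carbonyl carbon (C4a–C8a) and the ethoxy-bearing carbon to the ketene α-carbon (C5–C6) to give 12. Adduct 12 reopens to dienylketene 13 (only the geometry with ketene and vinyl cis is productive, and the opening is reversible), which closes ring A by a thermal disrotatory six-electron electrocyclization between the ketene carbon and the vinyl terminus (C8–C8a) to give 14, and enolization should deliver phenol 15 with OH, side chain and OEt on three adjacent carbons. This is the Danheiser benzannulation of a cyclobutenone with an alkoxyalkyne, a known reaction type that gives exactly this 2-substituted resorcinol monoether pattern. No lasting stereocenter is created, since the ring stereocenter of 12 is erased on reopening and the carbinol center stays racemic. Both the preference for the ynol ether over the internal dialkyl alkyne and the orientation of addition follow from the electron-rich, strongly polarized C≡C–O unit, an unactivated alkyne being inert to ketenes at this temperature. The [2+2] stage is held at 80 °C so that the ethoxyalkyne does not lose ethylene by retro-ene fragmentation, surplus volatile 10 offsets its self-condensation, and the K2CO3/MeOH work-up returns any phenol that was O-acylated by excess ketene.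

Step 7
Reactants: 15 racemic 2-[1-(tert-butyldimethylsilyloxy)octadec-2-yn-1-yl]-3-ethoxyphenol
Product: 16 racemic 3-ethoxy-2-(1-hydroxyoctadec-2-yn-1-yl)phenol
Conditions: TBAF, AcOH (1:1), THF, 0 °C to rt
Reagents that add atoms: none
Why: Fluoride-mediated silyl ether cleavage, driven by the Si–F bond and buffered with acetic acid, should free the carbinol without ionizing the electron-rich ortho-hydroxybenzylic alcohol, the racemic center being unchanged.

Step 8
Reactants: 16 racemic 3-ethoxy-2-(1-hydroxyoctadec-2-yn-1-yl)phenol
Product: 17 1-(2-ethoxy-6-hydroxyphenyl)octadec-2-yn-1-one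
Conditions: MnO2 (activated, excess), CH2Cl2, rt
Reagents that add atoms: none
Why: Activated MnO2 oxidizes benzylic and propargylic alcohols selectively (this carbinol is both) under neutral conditions that a free phenol tolerates, and the stereocenter is removed.

Step 9
Reactants: 17 1-(2-ethoxy-6-hydroxyphenyl)octadec-2-yn-1-one
Product: 19 5-ethoxy-2-pentadecyl-4H-chromen-4-one, via enaminone 18 (not isolated)
Conditions: Et2NH, EtOH, rt to 60 °C, then evaporation of the amine
Reagents that add atoms: none
Why: Aza-Michael addition of the secondary amine to the ynone gives enaminone 18, and intramolecular addition–elimination by the ortho phenol at the amine-bearing carbon then closes O1–C2 with loss of Et2NH (a net 6-endo-dig oxa-Michael cyclization of an ortho-hydroxyaryl ynone), which shuts off the 5-exo mode and avoids strong bases that isomerize alkyl ynones to allenones.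

Step 10
Reactants: 19 5-ethoxy-2-pentadecyl-4H-chromen-4-one
Product: 21 5-hydroxy-2-pentadecyl-4H-chromen-4-one, via dichloroboron chelate 20 (not isolated)
Conditions: BCl3 (1 M in CH2Cl2), CH2Cl2, −78 °C to rt; then H2O
Reagents that add atoms: none
Why: BCl3 binds between the C4 carbonyl and the peri O5, chloride dealkylates the activated ethyl ether by SN2 attack to give chelate 20, and aqueous work-up frees the 5-OH, a chelation-directed Lewis acid ether cleavage that should spare the pyranone enol ether and the alkyl chain.

**Compound list**

1 | heptadec-1-yne | CCCCCCCCCCCCCCCC#C | starting material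
2 | lithium heptadec-1-yn-1-ide | CCCCCCCCCCCCCCCC#C[Li] | intermediate
3 | octadec-2-ynal | CCCCCCCCCCCCCCCC#CC=O | intermediate
4 | ethoxyacetylene (ethoxyethyne) | C#COCC | starting material
5 | lithium ethoxyacetylide | [Li]C#COCC | intermediate
6 | racemic 1-ethoxyicosa-1,4-diyn-3-ol | CCCCCCCCCCCCCCCC#CC(O)C#COCC | intermediate
7 | racemic tert-butyl[(1-ethoxyicosa-1,4-diyn-3-yl)oxy]dimethylsilane | CCCCCCCCCCCCCCCC#CC(O[Si](C)(C)C(C)(C)C)C#COCC | intermediate
8 | 3-oxocyclobutane-1-carboxylic acid | O=C1CC(C(=O)O)C1 | starting material
9 | 3-bromocyclobutan-1-one | O=C1CC(Br)C1 | intermediate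
10 | cyclobut-2-en-1-one | O=C1CC=C1 | intermediate
11 | vinylketene (buta-1,3-dien-1-one) | C=CC=C=O | intermediate
12 | 2-[1-(tert-butyldimethylsilyloxy)octadec-2-yn-1-yl]-3-ethoxy-4-vinylcyclobut-2-en-1-one (racemic, mixture of diastereomers) | CCCCCCCCCCCCCCCC#CC(O[Si](C)(C)C(C)(C)C)C1=C(OCC)C(C=C)C1=O | intermediate
13 | racemic (3E)-2-[1-(tert-butyldimethylsilyloxy)octadec-2-yn-1-yl]-3-ethoxyhexa-1,3,5-trien-1-one (ketene and vinyl cis) | CCCCCCCCCCCCCCCC#CC(O[Si](C)(C)C(C)(C)C)C(=C=O)/C(OCC)=C\C=C | intermediate
14 | racemic 2-[1-(tert-butyldimethylsilyloxy)octadec-2-yn-1-yl]-3-ethoxycyclohexa-2,4-dien-1-one | CCCCCCCCCCCCCCCC#CC(O[Si](C)(C)C(C)(C)C)C1=C(OCC)C=CCC1=O | intermediate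
15 | racemic 2-[1-(tert-butyldimethylsilyloxy)octadec-2-yn-1-yl]-3-ethoxyphenol | CCCCCCCCCCCCCCCC#CC(O[Si](C)(C)C(C)(C)C)c1c(O)cccc1OCC | intermediate
16 | racemic 3-ethoxy-2-(1-hydroxyoctadec-2-yn-1-yl)phenol | CCCCCCCCCCCCCCCC#CC(O)c1c(O)cccc1OCC | intermediate
17 | 1-(2-ethoxy-6-hydroxyphenyl)octadec-2-yn-1-one | CCCCCCCCCCCCCCCC#CC(=O)c1c(O)cccc1OCC | intermediate
18 | 3-(diethylamino)-1-(2-ethoxy-6-hydroxyphenyl)octadec-2-en-1-one (mixture of double-bond isomers) | CCCCCCCCCCCCCCCC(=CC(=O)c1c(O)cccc1OCC)N(CC)CC | intermediate
19 | 5-ethoxy-2-pentadecyl-4H-chromen-4-one | CCCCCCCCCCCCCCCc1cc(=O)c2c(OCC)cccc2o1 | intermediate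
20 | 5-[(dichloroboranyl)oxy]-2-pentadecyl-4H-chromen-4-one (boron chelated to the C4 carbonyl) | CCCCCCCCCCCCCCCc1cc(=O)c2c(OB(Cl)Cl)cccc2o1 | intermediate
21 | 5-hydroxy-2-pentadecyl-4H-chromen-4-one | CCCCCCCCCCCCCCCc1cc(=O)c2c(O)cccc2o1 | target

**Step count.** Total: 10 steps. Longest linear sequence: 8 steps (steps 1, 2, 3, 6, 7, 8, 9, 10); the cyclobutenone branch (steps 4 and 5) joins at step 6.

**Steps most likely to fail**

Risk 1 (step 6). The cascade may be outrun by self-condensation of the unsubstituted cyclobutenone and its ketene. The ynol ether, inductively deactivated by the propargylic silyloxy group, may also add too slowly, so that ethylene loss from the ethoxyalkyne sets in before the [2+2] stage is complete. The fallback gives up the ring construction and takes the 1,2,3-trisubstituted arene from a bought aromatic. Commercial 2,6-dihydroxybenzaldehyde (O=Cc1c(O)cccc1O) is mono-O-ethylated (iodoethane, KHCO3, DMF, rt; the second hydroxyl is deactivated by its hydrogen bond to the aldehyde) to 2-ethoxy-6-hydroxybenzaldehyde F1. Addition of lithium heptadec-1-yn-1-ide 2 (2.2 equiv, from 1 and n-BuLi in THF, −78 °C to 0 °C; the first equivalent deprotonates the phenol) to F1 should give diol 16 after aqueous work-up. This fallback sets out from 1 and comes back to the route at 16, so steps 8 to 10 are unchanged.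

Risk 2 (step 5). Cyclobutenone may be lost to polymerization or evaporation during its generation, transfer and storage. The fallback produces the same vinylketene without it. Slow addition of commercial (E)-but-2-enoyl chloride (C/C=C/C(Cl)=O) to Et3N and 7 in toluene at rt should give vinylketene 11 by 1,4-dehydrochlorination. The ynol ether intercepts 11 to form 12; after the ammonium salt is filtered off, heating at 80 °C takes 12 through 13 and 14 to 15. This fallback sets out from 7 and comes back at 15; no compound outside the list is made (F0).

Risk 3 (step 9). The amine relay may stall at the enaminone stage, or the addition–elimination equilibrium may not be driven fully to the ring-closed side. The fallback switches to the classical diketone closure. Enaminone 18 (from 17 and Et2NH as in step 9) is hydrolyzed with aqueous HCl in THF to 1-(2-ethoxy-6-hydroxyphenyl)octadecane-1,3-dione F2. Acid-catalyzed cyclodehydration (cat. H2SO4, AcOH, 80 °C), the closing operation of Baker–Venkataraman-type chromone syntheses, should then give 19. This fallback sets out from 18 and comes back at 19.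

**Further compounds**

F1 | step 6 | 2-ethoxy-6-hydroxybenzaldehyde | CCOc1cccc(O)c1C=O
F0 | step 5 | none | none
F2 | step 9 | 1-(2-ethoxy-6-hydroxyphenyl)octadecane-1,3-dione | CCCCCCCCCCCCCCCC(=O)CC(=O)c1c(O)cccc1OCC
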